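**Retrosynthetic overview**
- The exocyclic C10=C14 methylene is unveiled last by protodesilylation of a cyclic allylsilane; the seven-membered ring B is closed just before that by ring-closing metathesis (C9=C10).
- The metathesis precursor comes from a C3 ketol (hydroxyl-directed reduction gives the trans-3,4-diol), whose C4 methyl carbinol is set by chelation-controlled MeMgBr addition.
- Key union (C5–C6): anti-aldol between the α′-enolate of a 2-methoxycyclopentenone (fragment A: C1–C5, C10, C14) and an α-isopropyl-β-silyloxy aldehyde (fragment B: C6–C9, C11–C13).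
- Fragment A: chiral-pool 4-hydroxycyclopentenone plus a 2-metallated allylsilane. Fragment B: Evans syn-aldol of an isovaleryl imide with acrolein.
- Ring order: ring A (five-membered) is present from the start; ring B (seven-membered) is formed at the end.

Assumption: "C1–C15" in the text means the guaiane numbering of the target (C15 = methyl on C4, C14 = CH2 on C10, C11–C13 = isopropyl on C7); the (R)-4-benzyloxazolidin-2-one is a recovered auxiliary and is listed as a reagent.

**Step 1**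
Reactants: 1 2,3-dibromoprop-1-ene
Product: 2 (2-bromoprop-2-en-1-yl)trichlorosilane
Conditions: HSiCl3, Et3N, CuCl (5 mol %), Et2O, 0 °C → rt
Reagents that add atoms: trichlorosilane, Cl[SiH](Cl)Cl
Why: Copper-catalysed silylation (substitution of the allylic bromide by the HSiCl3/Et3N-derived silyl nucleophile) takes only the allylic C–Br bond and leaves the vinyl bromide for later metalation; no stereocentre is formed.

**Step 2**
Reactants: 2 (2-bromoprop-2-en-1-yl)trichlorosilane
Product: 3 (2-bromoprop-2-en-1-yl)trimethylsilane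
Conditions: MeMgBr (3.3 equiv), Et2O, 0 °C → reflux
Reagents that add atoms: methylmagnesium bromide, C[Mg]Br
Why: Nucleophilic substitution at silicon by the Grignard reagent replaces the three Si–Cl bonds by methyl groups to give the robust allylsilane.

**Step 3**
Reactants: 4 (R)-4-hydroxycyclopent-2-en-1-one
Product: 5 (R)-4-[(tert-butyldimethylsilyl)oxy]cyclopent-2-en-1-one
Conditions: TBSCl, imidazole, DMF, 0 °C → rt
Reagents that add atoms: tert-butyldimethylsilyl chloride, CC(C)(C)[Si](C)(C)Cl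
Why: Silyl ether formation masks the hydroxyl as a bulky directing and leaving group without touching the carbinol stereocentre.

**Step 4**
Reactants: 5 (R)-4-[(tert-butyldimethylsilyl)oxy]cyclopent-2-en-1-one; 3 (2-bromoprop-2-en-1-yl)trimethylsilane
Product: 8 (R)-4-[3-(trimethylsilyl)prop-1-en-2-yl]cyclopent-2-en-1-one, via alkenyl Grignard reagent 6 (not isolated), via trans conjugate adduct 7 (not isolated)
Conditions: 3, Mg, THF, 45 °C; CuBr·SMe2 (10 mol %), THF, −78 °C, then 5; aq. NH4Cl; DBU, CH2Cl2, 0 °C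
Reagents that add atoms: none
Why: Copper-catalysed conjugate addition of the alkenyl Grignard reagent occurs anti to the silyloxy group, and E1cB loss of silanol then gives the transposed enone, so the only remaining stereocentre (C1, R here) is fixed by the chiral-pool carbinol.

**Step 5**
Reactants: 8 (R)-4-[3-(trimethylsilyl)prop-1-en-2-yl]cyclopent-2-en-1-one
Product: 9 (1S,4S,5S)-4-[3-(trimethylsilyl)prop-1-en-2-yl]-6-oxabicyclo[3.1.0]hexan-2-one
Conditions: 30 % aq. H2O2, NaOH (0.2 equiv), MeOH, −10 → 0 °C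
Reagents that add atoms: hydrogen peroxide, OO
Why: Weitz–Scheffer nucleophilic epoxidation attacks only the electron-poor enone C=C (the allylsilane alkene is inert to hydroperoxide anion) anti to the C1 substituent; the epoxide configuration is erased in step 6.

**Step 6**
Reactants: 9 (1S,4S,5S)-4-[3-(trimethylsilyl)prop-1-en-2-yl]-6-oxabicyclo[3.1.0]hexan-2-one
Product: 11 (R)-2-methoxy-4-[3-(trimethylsilyl)prop-1-en-2-yl]cyclopent-2-en-1-one, via methoxy hydroxy ketone 10 (not isolated)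
Conditions: NaOMe (0.3 equiv), MeOH, 0 °C → rt
Reagents that add atoms: methanol, CO
Why: Methoxide opens the epoxy ketone at the carbon α to the carbonyl and E1cB dehydration gives the 2-methoxy enone, a masked C3 ketone that blocks enolisation on that side and never passes through the symmetric 1,2-dione; low temperature and short time protect the γ-stereocentre C1.

**Step 7**
Reactants: 12 3-methylbutanoyl chloride
Product: 13 (R)-4-benzyl-3-(3-methylbutanoyl)-1,3-oxazolidin-2-one
Conditions: (R)-4-benzyl-1,3-oxazolidin-2-one, n-BuLi, THF, −78 °C; then 12, −78 → 0 °C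
Reagents that add atoms: (R)-4-benzyl-1,3-oxazolidin-2-one, O=C1N[C@H](Cc2ccccc2)CO1
Why: N-Acylation of the lithiated oxazolidinone installs the recoverable auxiliary that controls the next step.

**Step 8**
Reactants: 13 (R)-4-benzyl-3-(3-methylbutanoyl)-1,3-oxazolidin-2-one; 14 prop-2-enal
Product: 16 (R)-4-benzyl-3-[(2R,3S)-3-hydroxy-2-(propan-2-yl)pent-4-enoyl]-1,3-oxazolidin-2-one, via Z boron enolate 15 (not isolated)
Conditions: Bu2BOTf, iPr2NEt, CH2Cl2, −78 → 0 °C; 14, −78 → 0 °C; pH 7 buffer, MeOH, 30 % H2O2, 0 °C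
Reagents that add atoms: none
Why: Evans syn-aldol: the Z-boron enolate reacts through a Zimmerman–Traxler chair on the face away from the benzyl group, setting C7 (R) and C8 (S) syn in one step.

**Step 9**
Reactants: 16 (R)-4-benzyl-3-[(2R,3S)-3-hydroxy-2-(propan-2-yl)pent-4-enoyl]-1,3-oxazolidin-2-one
Product: 17 (R)-4-benzyl-3-[(2R,3S)-2-(propan-2-yl)-3-[(triethylsilyl)oxy]pent-4-enoyl]-1,3-oxazolidin-2-one
Conditions: Et3SiOTf, 2,6-lutidine, CH2Cl2, −78 → 0 °C
Reagents that add atoms: triethylsilyl trifluoromethanesulfonate, CC[Si](CC)(CC)OS(=O)(=O)C(F)(F)F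
Why: Silylation blocks retro-aldol and gives a bulky, non-chelating C8 substituent that survives the enolate and Grignard steps and falls off under mild acid.

**Step 10**
Reactants: 17 (R)-4-benzyl-3-[(2R,3S)-2-(propan-2-yl)-3-[(triethylsilyl)oxy]pent-4-enoyl]-1,3-oxazolidin-2-one
Product: 18 (2S,3S)-2-(propan-2-yl)-3-[(triethylsilyl)oxy]pent-4-en-1-ol
Conditions: LiBH4, MeOH (1.1 equiv), THF, 0 °C
Reagents that add atoms: none
Why: Reductive cleavage of the imide gives the primary alcohol and returns the auxiliary without epimerising C7 (the descriptor changes only through CIP priorities).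

**Step 11**
Reactants: 18 (2S,3S)-2-(propan-2-yl)-3-[(triethylsilyl)oxy]pent-4-en-1-ol
Product: 19 (2R,3S)-2-(propan-2-yl)-3-[(triethylsilyl)oxy]pent-4-enal
Conditions: Dess–Martin periodinane, pyridine, CH2Cl2, 0 °C → rt
Reagents that add atoms: none
Why: Buffered Dess–Martin oxidation gives the α-branched aldehyde without epimerisation; it is used at once.

**Step 12**
Reactants: 11 (R)-2-methoxy-4-[3-(trimethylsilyl)prop-1-en-2-yl]cyclopent-2-en-1-one; 19 (2R,3S)-2-(propan-2-yl)-3-[(triethylsilyl)oxy]pent-4-enal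
Product: 21 (4S,5S)-5-[(1S,2S,3S)-1-hydroxy-2-(propan-2-yl)-3-[(triethylsilyl)oxy]pent-4-en-1-yl]-2-methoxy-4-[3-(trimethylsilyl)prop-1-en-2-yl]cyclopent-2-en-1-one, via lithium dienolate 20 (not isolated)
Conditions: 11, LiN(iPr)2, THF, −78 °C; then 19, −78 °C; AcOH
Reagents that add atoms: none
Why: Kinetic deprotonation gives only the α′ (C5) lithium enolate, and the aldol addition through a closed Zimmerman–Traxler transition state bonds C5 anti to the C1 substituent, gives the 5,6-anti adduct from the E-configured cyclic enolate, and follows Felkin–Anh with the silyloxy-bearing C8 branch as the large group (6,7-syn).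

**Step 13**
Reactants: 21 (4S,5S)-5-[(1S,2S,3S)-1-hydroxy-2-(propan-2-yl)-3-[(triethylsilyl)oxy]pent-4-en-1-yl]-2-methoxy-4-[3-(trimethylsilyl)prop-1-en-2-yl]cyclopent-2-en-1-one
Product: 23 (2S,3S,4S)-3-[(1S,2R,3S)-1,3-dihydroxy-2-(propan-2-yl)pent-4-en-1-yl]-2-hydroxy-2-methyl-4-[3-(trimethylsilyl)prop-1-en-2-yl]cyclopentan-1-one, via enol ether carbinol 22 (not isolated)
Conditions: MeMgBr (4 equiv), THF/CH2Cl2, −78 → −40 °C; then AcOH/THF/H2O (3:1:1), 35 °C
Reagents that add atoms: methylmagnesium bromide, C[Mg]Br; water, O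
Why: Chelation-controlled Grignard 1,2-addition: the C6 magnesium alkoxide ties the side chain to the ketone and methyl enters axially on the chelate, anti to H5 (C4 hydroxyl syn to the C6 hydroxyl); mild acid then hydrolyses the enol ether to the C3 ketone and removes the triethylsilyl group while the allylsilane survives.

**Step 14**
Reactants: 23 (2S,3S,4S)-3-[(1S,2R,3S)-1,3-dihydroxy-2-(propan-2-yl)pent-4-en-1-yl]-2-hydroxy-2-methyl-4-[3-(trimethylsilyl)prop-1-en-2-yl]cyclopentan-1-one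
Product: 24 (1S,2S,3S,4S)-3-[(1S,2R,3S)-1,3-dihydroxy-2-(propan-2-yl)pent-4-en-1-yl]-2-methyl-4-[3-(trimethylsilyl)prop-1-en-2-yl]cyclopentane-1,2-diol
Conditions: Me4NBH(OAc)3, MeCN/AcOH (1:1), −30 → 0 °C
Reagents that add atoms: none
Why: Hydroxyl-directed (Evans–Saksena type) reduction: the tertiary C4 hydroxyl binds the acetoxyborohydride and delivers hydride to its own face of the C3 ketone, giving the trans-3,4-diol.

**Step 15**
Reactants: 24 (1S,2S,3S,4S)-3-[(1S,2R,3S)-1,3-dihydroxy-2-(propan-2-yl)pent-4-en-1-yl]-2-methyl-4-[3-(trimethylsilyl)prop-1-en-2-yl]cyclopentane-1,2-diol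
Product: 25 (1S,2S,3S,4S)-3-[(1S,2R,3S)-1,3-diacetoxy-2-(propan-2-yl)pent-4-en-1-yl]-2-hydroxy-2-methyl-4-[3-(trimethylsilyl)prop-1-en-2-yl]cyclopentyl acetate
Conditions: Ac2O, pyridine, DMAP (10 mol %), CH2Cl2, 0 °C → rt
Reagents that add atoms: acetic anhydride, CC(=O)OC(C)=O
Why: Acylation esterifies the three secondary hydroxyls (C3, C6, C8) while the hindered tertiary C4 hydroxyl stays free, as in the target.

**Step 16**
Reactants: 25 (1S,2S,3S,4S)-3-[(1S,2R,3S)-1,3-diacetoxy-2-(propan-2-yl)pent-4-en-1-yl]-2-hydroxy-2-methyl-4-[3-(trimethylsilyl)prop-1-en-2-yl]cyclopentyl acetate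
Product: 26 (1S,3S,4S,5S,6S,7R,8S)-4-hydroxy-14-(trimethylsilyl)guai-9-ene-3,6,8-triyl triacetate
Conditions: second-generation Grubbs catalyst RuCl2(=CHPh)(PCy3)(SIMes) (10 mol %), CH2Cl2 (2 mM), 40 °C
Reagents that add atoms: none
Why: Ring-closing metathesis between the C8 vinyl group and the 1,1-disubstituted allylsilane alkene forms the trans-fused seven-membered ring as a cyclic allylsilane, driven by loss of ethene; no stereocentre is touched.

**Step 17**
Reactants: 26 (1S,3S,4S,5S,6S,7R,8S)-4-hydroxy-14-(trimethylsilyl)guai-9-ene-3,6,8-triyl triacetate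
Product: 27 (1S,3S,4S,5S,6S,7R,8S)-4-hydroxyguai-10(14)-ene-3,6,8-triyl triacetate
Conditions: CF3CO2H (0.3 equiv), wet CH2Cl2, 0 °C → rt
Reagents that add atoms: none
Why: Protodesilylation (SE2′): protonation at C9 gives the β-silyl cation at C10 and loss of silicon moves the double bond to the exocyclic C10=C14 position; acetates and the tertiary alcohol are untouched.

**Compound list**
1 | 2,3-dibromoprop-1-ene | C=C(Br)CBr | starting material
2 | (2-bromoprop-2-en-1-yl)trichlorosilane | C=C(Br)C[Si](Cl)(Cl)Cl | intermediate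
3 | (2-bromoprop-2-en-1-yl)trimethylsilane | C=C(Br)C[Si](C)(C)C | intermediate
4 | (R)-4-hydroxycyclopent-2-en-1-one | O=C1C=C[C@H](O)C1 | starting material
5 | (R)-4-[(tert-butyldimethylsilyl)oxy]cyclopent-2-en-1-one | O=C1C=C[C@H](O[Si](C)(C)C(C)(C)C)C1 | intermediate
6 | bromo[3-(trimethylsilyl)prop-1-en-2-yl]magnesium | C=C([Mg]Br)C[Si](C)(C)C | intermediate
7 | (3S,4R)-4-[(tert-butyldimethylsilyl)oxy]-3-[3-(trimethylsilyl)prop-1-en-2-yl]cyclopentan-1-one | O=C1C[C@@H](C(=C)C[Si](C)(C)C)[C@H](O[Si](C)(C)C(C)(C)C)C1 | intermediate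
8 | (R)-4-[3-(trimethylsilyl)prop-1-en-2-yl]cyclopent-2-en-1-one | O=C1C=C[C@H](C(=C)C[Si](C)(C)C)C1 | intermediate
9 | (1S,4S,5S)-4-[3-(trimethylsilyl)prop-1-en-2-yl]-6-oxabicyclo[3.1.0]hexan-2-one | O=C1C[C@@H](C(=C)C[Si](C)(C)C)[C@@H]2O[C@H]12 | intermediate
10 | (2R,3S,4S)-3-hydroxy-2-methoxy-4-[3-(trimethylsilyl)prop-1-en-2-yl]cyclopentan-1-one | O=C1C[C@@H](C(=C)C[Si](C)(C)C)[C@H](O)[C@H]1OC | intermediate
11 | (R)-2-methoxy-4-[3-(trimethylsilyl)prop-1-en-2-yl]cyclopent-2-en-1-one (fragment A) | O=C1C[C@@H](C(=C)C[Si](C)(C)C)C=C1OC | intermediate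
12 | 3-methylbutanoyl chloride | CC(C)CC(Cl)=O | starting material
13 | (R)-4-benzyl-3-(3-methylbutanoyl)-1,3-oxazolidin-2-one | CC(C)CC(=O)N1C(=O)OC[C@H]1Cc1ccccc1 | intermediate
14 | prop-2-enal | C=CC=O | starting material
15 | dibutylboron Z-enolate of 13 | CCCCB(CCCC)O/C(=C\C(C)C)N1C(=O)OC[C@H]1Cc1ccccc1 | intermediate
16 | (R)-4-benzyl-3-[(2R,3S)-3-hydroxy-2-(propan-2-yl)pent-4-enoyl]-1,3-oxazolidin-2-one | C=C[C@H](O)[C@@H](C(C)C)C(=O)N1C(=O)OC[C@H]1Cc1ccccc1 | intermediate
17 | (R)-4-benzyl-3-[(2R,3S)-2-(propan-2-yl)-3-[(triethylsilyl)oxy]pent-4-enoyl]-1,3-oxazolidin-2-one | C=C[C@H](O[Si](CC)(CC)CC)[C@@H](C(C)C)C(=O)N1C(=O)OC[C@H]1Cc1ccccc1 | intermediate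
18 | (2S,3S)-2-(propan-2-yl)-3-[(triethylsilyl)oxy]pent-4-en-1-ol | C=C[C@H](O[Si](CC)(CC)CC)[C@@H](C(C)C)CO | intermediate
19 | (2R,3S)-2-(propan-2-yl)-3-[(triethylsilyl)oxy]pent-4-enal (fragment B) | C=C[C@H](O[Si](CC)(CC)CC)[C@@H](C(C)C)C=O | intermediate
20 | lithium cross-conjugated dienolate of 11 (C1 unchanged) | [Li]OC1=C[C@@H](C(=C)C[Si](C)(C)C)C=C1OC | intermediate
21 | (4S,5S)-5-[(1S,2S,3S)-1-hydroxy-2-(propan-2-yl)-3-[(triethylsilyl)oxy]pent-4-en-1-yl]-2-methoxy-4-[3-(trimethylsilyl)prop-1-en-2-yl]cyclopent-2-en-1-one | C=C[C@H](O[Si](CC)(CC)CC)[C@@H](C(C)C)[C@H](O)[C@H]1C(=O)C(OC)=C[C@@H]1C(=C)C[Si](C)(C)C | intermediate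
22 | (1S,4S,5S)-5-[(1S,2S,3S)-1-hydroxy-2-(propan-2-yl)-3-[(triethylsilyl)oxy]pent-4-en-1-yl]-2-methoxy-1-methyl-4-[3-(trimethylsilyl)prop-1-en-2-yl]cyclopent-2-en-1-ol | C=C[C@H](O[Si](CC)(CC)CC)[C@@H](C(C)C)[C@H](O)[C@H]1[C@](C)(O)C(OC)=C[C@@H]1C(=C)C[Si](C)(C)C | intermediate
23 | (2S,3S,4S)-3-[(1S,2R,3S)-1,3-dihydroxy-2-(propan-2-yl)pent-4-en-1-yl]-2-hydroxy-2-methyl-4-[3-(trimethylsilyl)prop-1-en-2-yl]cyclopentan-1-one | C=C[C@H](O)[C@@H](C(C)C)[C@H](O)[C@H]1[C@](C)(O)C(=O)C[C@@H]1C(=C)C[Si](C)(C)C | intermediate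
24 | (1S,2S,3S,4S)-3-[(1S,2R,3S)-1,3-dihydroxy-2-(propan-2-yl)pent-4-en-1-yl]-2-methyl-4-[3-(trimethylsilyl)prop-1-en-2-yl]cyclopentane-1,2-diol | C=C[C@H](O)[C@@H](C(C)C)[C@H](O)[C@H]1[C@](C)(O)[C@@H](O)C[C@@H]1C(=C)C[Si](C)(C)C | intermediate
25 | (1S,2S,3S,4S)-3-[(1S,2R,3S)-1,3-diacetoxy-2-(propan-2-yl)pent-4-en-1-yl]-2-hydroxy-2-methyl-4-[3-(trimethylsilyl)prop-1-en-2-yl]cyclopentyl acetate | C=C[C@H](OC(C)=O)[C@@H](C(C)C)[C@H](OC(C)=O)[C@H]1[C@](C)(O)[C@@H](OC(C)=O)C[C@@H]1C(=C)C[Si](C)(C)C | intermediate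
26 | (1S,3S,4S,5S,6S,7R,8S)-4-hydroxy-14-(trimethylsilyl)guai-9-ene-3,6,8-triyl triacetate (trans-fused; guaiane numbering) | C[Si](C)(C)CC1=C[C@H](OC(C)=O)[C@@H](C(C)C)[C@H](OC(C)=O)[C@@H]2[C@@H]1C[C@H](OC(C)=O)[C@@]2(C)O | intermediate
27 | (1S,3S,4S,5S,6S,7R,8S)-4-hydroxyguai-10(14)-ene-3,6,8-triyl triacetate (guaiane numbering) | C=C1C[C@H](OC(C)=O)[C@@H](C(C)C)[C@H](OC(C)=O)[C@@H]2[C@@H]1C[C@H](OC(C)=O)[C@@]2(C)O | target

**Totals**
Total step count: 17. Longest linear sequence: 11 steps (steps 1, 2, 4, 5, 6, 12, 13, 14, 15, 16, 17; the branch through steps 7–11 and 12–17 is equally long).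

**Steps most likely to fail**

Step 12 (fragment aldol). The anti preference of the cyclic E-enolate and the Felkin preference of aldehyde 19 reinforce each other only if the silyloxy-bearing C8 branch, not the isopropyl group, acts as the large substituent; otherwise much C6 epimer forms. Fallback: set out from 21 as the epimer mixture and fix C6 by directed reduction instead of aldol face selectivity. The mixture is treated with MeMgBr as in step 13 but worked up with aq. NH4Cl only, so the enol ether survives; this gives 22 together with its C6 epimer, the epimeric enol ether carbinol F1. Oxidising the mixture with Dess–Martin periodinane/pyridine converges both on the β-hydroxy ketone with C6 as carbonyl, the C6 ketone F2. Narasaka–Prasad reduction (Et2BOMe, NaBH4, THF/MeOH, −78 °C), with the tertiary C4 hydroxyl holding the boron chelate, gives the 4,6-syn diol, which is 22; the AcOH/THF/H2O treatment of step 13 then delivers 23, where the route is rejoined.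

Step 13 (C4 methyl carbinol). If chelation by the C6 alkoxide does not control the face of MeMgBr attack, the C4 epimer results. Fallback: set out from 21 and build C4 by electrophilic hydroxylation instead of nucleophilic methylation. Silylation (Et3SiOTf, 2,6-lutidine) gives the bis-silyl ether F3; Wittig methylenation (Ph3P=CH2, THF) gives the cross-conjugated dienol ether F4; wet oxalic acid on silica hydrolyses the enol ether to the α-methylene ketone F5. Conjugate reduction with LiBH(s-Bu)3 at −78 °C forms the C3 enolate regiospecifically, and 3-phenyl-2-(phenylsulfonyl)oxaziridine in the same flask hydroxylates C4 on the face anti to the C5 side chain, giving the silylated ketol F6. AcOH/THF/H2O removes both triethylsilyl groups and returns 23.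

Step 16 (ring-closing metathesis). A trisubstituted olefin must form from a hindered 1,1-disubstituted allylsilane and a vinyl group next to an acetoxy carbon. Fallback: set out from 24 and close the ring before acylation, so that the substrate is a free allylic alcohol (hydroxyl-assisted initiation, less steric load at C8). The same ruthenium carbene in CH2Cl2 at 40 °C gives the cyclic allylsilane tetraol F7, and Ac2O/pyridine/DMAP then esterifies the three secondary hydroxyls to give 26, where the route is rejoined.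

**Further compounds**
F1 | step 12 | C6 epimer of 22: (1S,4S,5S)-5-[(1R,2S,3S)-1-hydroxy-2-(propan-2-yl)-3-[(triethylsilyl)oxy]pent-4-en-1-yl]-2-methoxy-1-methyl-4-[3-(trimethylsilyl)prop-1-en-2-yl]cyclopent-2-en-1-ol | C=C[C@H](O[Si](CC)(CC)CC)[C@@H](C(C)C)[C@@H](O)[C@H]1[C@](C)(O)C(OC)=C[C@@H]1C(=C)C[Si](C)(C)C
F2 | step 12 | C6 ketone: 22 with the C6 carbinol oxidised to C=O | C=C[C@H](O[Si](CC)(CC)CC)[C@@H](C(C)C)C(=O)[C@H]1[C@](C)(O)C(OC)=C[C@@H]1C(=C)C[Si](C)(C)C
F3 | step 13 | 21 with the C6 hydroxyl as its triethylsilyl ether | C=C[C@H](O[Si](CC)(CC)CC)[C@@H](C(C)C)[C@H](O[Si](CC)(CC)CC)[C@H]1C(=O)C(OC)=C[C@@H]1C(=C)C[Si](C)(C)C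
F4 | step 13 | 4-methylidene dienol ether: F3 with C4=O replaced by C4=CH2 | C=C[C@H](O[Si](CC)(CC)CC)[C@@H](C(C)C)[C@H](O[Si](CC)(CC)CC)[C@H]1C(=C)C(OC)=C[C@@H]1C(=C)C[Si](C)(C)C
F5 | step 13 | α-methylene ketone: C3 ketone with exocyclic C4=CH2 and both silyl ethers | C=C[C@H](O[Si](CC)(CC)CC)[C@@H](C(C)C)[C@H](O[Si](CC)(CC)CC)[C@H]1C(=C)C(=O)C[C@@H]1C(=C)C[Si](C)(C)C
F6 | step 13 | 6,8-bis(triethylsilyl) ether of 23 | C=C[C@H](O[Si](CC)(CC)CC)[C@@H](C(C)C)[C@H](O[Si](CC)(CC)CC)[C@H]1[C@](C)(O)C(=O)C[C@@H]1C(=C)C[Si](C)(C)C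
F7 | step 16 | (1S,3S,4S,5S,6S,7R,8S)-14-(trimethylsilyl)guai-9-ene-3,4,6,8-tetrol | C[Si](C)(C)CC1=C[C@H](O)[C@@H](C(C)C)[C@H](O)[C@@H]2[C@@H]1C[C@H](O)[C@@]2(C)O
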